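## Analysis of the target

Target 35 is a labdane with a trans-fused decalin. Ring A (C1–C5, C10) carries the 3β-acetoxy group and the C4 gem-dimethyl group. Ring B (C5–C10) carries the C17 methyl on C8, the angular C20 methyl on C10 and, on C9, a tertiary hydroxyl and the chain C11–C12 that ends in an α-substituted butenolide (C13=C14, C15 as OCH2, C16 as the carbonyl). The five stereocentres are 3S,5S,8R,9R,10S: the acetate and the C17 methyl are equatorial, H-5 and the C20 methyl are trans-diaxial, and the C9 hydroxyl is axial on the α face, cis to C17 and anti to C20, so the side chain is equatorial. C8, C9 and C10 are contiguous and two of them are fully substituted; C4, C5 and C10 are as crowded, with the axial C4 methyl and the C20 methyl 1,3-diaxial. The tertiary C9 alcohol next to quaternary C10 can ionise and rearrange in strong acid, the acetate does not survive hydrides, organometallics or strong base, and the butenolide is a reducible, base-sensitive acceptor, so acetate and butenolide must appear last. The hard part is placing two fully substituted stereocentres (C9, C10) among centres that cannot be corrected by epimerisation. The strategy rests on one feature: quaternary C10 is bonded to C9, whose oxidation level traces back to a carbonyl group, so C9=C10 can be an enol ether whose one-electron oxidation makes C10 an electrophile for C5, and the same C9 later serves as the ketone across which ring B is closed.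

## Retrosynthetic reasoning

**35 ⇒ 33.** The C13=C14 double bond and the acetate are removed together, giving the triol β-hydroxy-γ-lactone 33. Forward, both secondary hydroxyls are acetylated (34) and the C14 acetate, β to the lactone carbonyl, leaves by elimination. The two most fragile groups are thus made in the last operation, and the elimination can only give the endocyclic alkene.

**33 ⇒ 30 ⇒ 28 + 29.** The γ-lactone is traced to the spiro δ-lactone 28, in which the C16 carboxyl is esterified by the C9 oxygen. C13–C14 is cut as an aldol bond between the enolate of 28 and aldehyde 29. C13 is the only enolisable position of 28, and the lactone hides the tertiary alcohol during the enolate step. Forward, freeing the C15 hydroxyl must trigger the ring switch from δ- to γ-lactone (via 31 and 32).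

**28 ⇒ 26 ⇒ 25.** C16 is taken back to a primary alcohol and then to its benzyl ether, a group inert to organometallics and to low-valent titanium. Forward: hydrogenolysis, then oxidative lactonisation through lactol 27.

**25 ⇒ 23.** The C8–C9 bond of ring B is cut to the ketone–alkene 23. This cut makes the two adjacent stereocentres in one event with hydroxyl and methyl cis, because oxygen and C17 end on the same metal atom (titanacycle 24), and C17 arrives already as a methyl carbon. Adding a side chain to a C9 ketone of a finished decalin would have to come from the more hindered β face.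

**23 ⇒ 22 ⇒ 19 + 21 (from 20).** The C9–C11 bond is cut as a Grignard addition to the non-enolisable aldehyde 19, followed by oxidation.

**19 ⇒ 18 ⇒ 15 + 16.** The C7–C8 bond is cut as a B-alkyl Suzuki coupling of borane 17 with 16. The homologation is done while C9 is still an acetal, so the borane sees no carbonyl group.

**15 ⇒ 14.** This is the central cut, C5–C10. In 14 both ends are nucleophilic alkene carbons (enol ether C9=C10, allylsilane C5=C6–C7–Si); forward, anodic oxidation reverses the polarity of the enol ether. The cut makes quaternary C10 already bonded to C9 at the aldehyde level, closes ring A, sets C5 and C10 under control of C3, and leaves a vinyl group on C5 for the growth of ring B.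

**14 ⇒ 11 + 12; 11 ⇒ 9 + 10; 9 ⇒ 8 ⇒ 7.** The enol ether comes last from the methyl ketone by a Wittig reaction (ylide 13), because enol ethers poison metathesis catalysts. The allylsilane comes from the vinyl group of 9 by cross-metathesis with 10. The ketone is kept as a ketal until the aldehyde chemistry is over.

**7 ⇒ 3 + 4; 3 ⇒ 2 ⇒ 1.** The C3–C4 bond is cut as an asymmetric reverse prenylation (prenylborane 5, borinate 6). One step gives the C3 carbinol, the quaternary C4 and the vinyl group; C3 is the only stereocentre set by a reagent, all others are relayed from it. Aldehyde 3 comes from 1 by ketalisation and partial reduction.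

## Alternatives that were turned down

**Alternative 1:** C4–C5 and C9–C10 are cut at once, back to the acyclic (S)-epoxy β-keto ester A2. Forward, an alkylaluminium chloride opens the epoxide at C4, the E-alkene attacks through C5 and the keto ester enol closes ring B at C10, giving the 3β-hydroxy decalone ester A1.
- For: both rings and four stereocentres (C3, C5, C10, C9) form in one step from a precursor a few steps from commercial terpene material. The trans fusion and the equatorial C3 hydroxyl follow from the chair–chair cation–olefin pathway. In steps to the decalin it is clearly stronger than the chosen route.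
- Against: A1 has hydrogen on C9 and a ketone at C8. C9 must still be hydroxylated on the correct face. C8 must be turned into a methyl-bearing carbon by olefination and hydrogenation; hydrogen would reach the C8=C17 alkene from the open α face (also the face of a directing 9α-hydroxyl), which puts the methyl axial on the β face, the opposite of 35. The ester carbon next to a tertiary alcohol and a ketone, a retro-Claisen-prone array, must be extended by five carbons.
- Comparison: the chosen strategy needs more steps to the bicycle, but makes C8 and C9 in one bond-forming step with their cis relation enforced and with C17 already a methyl carbon.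

**Alternative 2:** C5–C10 and C8–C9 are cut to the triene A4, an (E)-β-methyl enoate tethered to an (E,E)-1-siloxydiene. Forward, a thermal or Lewis-acid-promoted intramolecular Diels–Alder reaction gives the octalin A3 with a C8 silyl ether and a C9 ester.
- For: both rings and four stereocentres (C5, C10, C8, C9) form in one concerted step, and A4 could be made from alcohol 7 of the chosen route. In bonds formed per step it is stronger.
- Against: the dienophile is β,β-disubstituted and must form quaternary C10 while bonding to C5, which sits next to quaternary C4, so the cycloaddition is sterically disfavoured at both new bonds. The ester is on the dienophile carbon remote from the tether, so cis- versus trans-fusion is not enforced. A3 has oxygen at C8 where 35 has methyl and hydrogen at C9 where 35 has hydroxyl, so C9 hydroxylation, replacement of the C8 oxygen by a methyl group with the right configuration, reduction of C6=C7 and ester homologation remain.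
- Comparison: the radical-cation closure of the chosen route is an early-transition-state process that is less sensitive to this crowding, and it leads to the correct oxidation pattern at C8 and C9.

**Alternative 3:** C6–C7 and C8–C9 are cut to the ring A iodide A6 and acrolein A7. Forward, a trialkylborane with oxygen generates the primary C6 radical from A6, it adds to A7, and the boron enolate adds to the C9 ketone, giving the β-hydroxy aldehyde A5.
- For: ring B, the tertiary C9 alcohol and both C8/C9 stereocentres form in one step from a cheap three-carbon partner, and a closed aldol transition state should place oxygen and formyl cis. In directness toward the C9 alcohol it equals the ring B step of the chosen route.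
- Against: it does not solve ring A; A6 contains the C5/C10 pair and would itself come from acetal 15 by several extra steps. C8 arrives as a formyl group, one oxidation level too high, and its deoxygenation must be done on a β-hydroxy aldehyde that is prone to retro-aldol cleavage. The aldol addition to a ketone flanked by a quaternary carbon is reversible, and intermolecular radical addition competes with reduction and with oligomerisation of A7.
- Comparison: the chosen route obtains C17 as a methyl group directly by protonolysis of a titanium–carbon bond.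

Key step: step 8

## Route

Remarks on the chemistry: atoms are numbered as in labdanes (C1–C20) throughout, and 4, 10, 12, 16, 20 and 29 are taken as commercial. The Wittig step should give both geometric isomers of 14; the E isomer is drawn and the mixture is meant to be electrolysed, because the C9=C10 geometry is lost in step 8.

Step 1
Reactants: 1 ethyl levulinate (ethyl 4-oxopentanoate)
Product: 2 ethyl 3-(2-methyl-1,3-dioxolan-2-yl)propanoate
Conditions: HOCH2CH2OH, TsOH (cat.), toluene, reflux, Dean–Stark
Reagents that add atoms: ethylene glycol OCCO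
Why: Acid-catalysed ketalisation with azeotropic removal of water; the ketone (later C10) must be masked so that only the ester terminus is reduced and prenylated.

Step 2
Reactants: 2 ethyl 3-(2-methyl-1,3-dioxolan-2-yl)propanoate
Product: 3 3-(2-methyl-1,3-dioxolan-2-yl)propanal
Conditions: iBu2AlH, CH2Cl2, −78 °C; aq. KNaC4H4O6
Reagents that add atoms: none
Why: Partial reduction of the ester; the tetrahedral aluminium hemiacetal is stable at −78 °C and releases the aldehyde only on work-up, and the ketal is inert.

Step 3
Reactants: 3 3-(2-methyl-1,3-dioxolan-2-yl)propanal; 4 3-methylbuta-1,2-diene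
Product: 7 (3S)-4,4-dimethyl-1-(2-methyl-1,3-dioxolan-2-yl)hex-5-en-3-ol, via prenylborane 5 (not isolated), via borinate 6 (not isolated)
Conditions: (+)-Ipc2BH [from (−)-α-pinene], 4, THF, −25 → 0 °C; then 3, −78 °C; NaOH, H2O2, 0 °C → rt
Reagents that add atoms: none
Why: Asymmetric allylboration in its reverse-prenyl form: hydroboration of 4 gives B-prenylborane 5, which adds to the aldehyde with allylic transposition through a closed six-membered chair transition state, so C3–C4, the quaternary C4 and the vinyl group arise together. The (−)-α-pinene-derived isopinocampheyl groups direct the attack to the Re face of the aldehyde, which is the (S) carbinol here because the new quaternary carbon outranks the chain; oxidative cleavage of borinate 6 frees the alcohol.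

Step 4
Reactants: 7 (3S)-4,4-dimethyl-1-(2-methyl-1,3-dioxolan-2-yl)hex-5-en-3-ol
Product: 8 tert-butyl{[(3S)-4,4-dimethyl-1-(2-methyl-1,3-dioxolan-2-yl)hex-5-en-3-yl]oxy}dimethylsilane
Conditions: TBSOTf, 2,6-lutidine, CH2Cl2, −78 → 0 °C
Reagents that add atoms: tert-butyldimethylsilyl trifluoromethanesulfonate CC(C)(C)[Si](C)(C)OS(=O)(=O)C(F)(F)F
Why: Silylation of a neopentyl secondary alcohol needs the silyl triflate; cold, buffered conditions leave the ketal intact. The bulky silyl ether must survive mild acid, organometallics and electrolysis, and its size supports the equatorial preference used in step 8.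

Step 5
Reactants: 8 tert-butyl{[(3S)-4,4-dimethyl-1-(2-methyl-1,3-dioxolan-2-yl)hex-5-en-3-yl]oxy}dimethylsilane
Product: 9 (5S)-5-[(tert-butyldimethylsilyl)oxy]-6,6-dimethyloct-7-en-2-one
Conditions: PPTS, acetone/H2O, 55 °C
Reagents that add atoms: water O
Why: Mild ketal hydrolysis by exchange with wet acetone; the hindered secondary silyl ether tolerates pyridinium tosylate. The acid step is placed before the acid-sensitive allylsilane is made.

Step 6
Reactants: 9 (5S)-5-[(tert-butyldimethylsilyl)oxy]-6,6-dimethyloct-7-en-2-one; 10 allyltrimethylsilane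
Product: 11 (5S,7E)-5-[(tert-butyldimethylsilyl)oxy]-6,6-dimethyl-9-(trimethylsilyl)non-7-en-2-one
Conditions: second-generation Hoveyda–Grubbs catalyst (5 mol %), 10 (5 equiv), CH2Cl2, 40 °C
Reagents that add atoms: none
Why: Olefin cross-metathesis between a vinyl group on a quaternary carbon, which does not homodimerise, and an excess of a fast-reacting partner. The adjacent quaternary centre should enforce the E geometry; ketone and silyl ether are tolerated.

Step 7
Reactants: 11 (5S,7E)-5-[(tert-butyldimethylsilyl)oxy]-6,6-dimethyl-9-(trimethylsilyl)non-7-en-2-one; 12 (methoxymethyl)triphenylphosphonium chloride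
Product: 14 tert-butyl{[(1E,5S,7E)-1-methoxy-2,6,6-trimethyl-9-(trimethylsilyl)nona-1,7-dien-5-yl]oxy}dimethylsilane, via ylide 13 (not isolated)
Conditions: 12, KN(SiMe3)2, THF, 0 °C; then 11, 0 °C → rt
Reagents that add atoms: none
Why: Wittig methoxymethylenation of the methyl ketone installs C9 at the aldehyde oxidation level as an electron-rich enol ether; the basic, non-acidic conditions spare the silyl ether and the allylsilane. The Z isomer formed alongside is carried on, since C9 is not stereogenic in 15.

Step 8
Reactants: 14 tert-butyl{[(1E,5S,7E)-1-methoxy-2,6,6-trimethyl-9-(trimethylsilyl)nona-1,7-dien-5-yl]oxy}dimethylsilane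
Product: 15 tert-butyl{[(1S,3S,4S)-4-(dimethoxymethyl)-3-ethenyl-2,2,4-trimethylcyclohexyl]oxy}dimethylsilane
Conditions: reticulated vitreous carbon anode, Pt cathode, undivided cell, constant current (2.2 F/mol), 0.1 M LiClO4, MeOH/THF 1:4, 2,6-lutidine (6 equiv), rt
Reagents that add atoms: methanol CO
Why: The trisubstituted enol ether is the most easily oxidised group in 14, so the anode removes one electron from C9=C10 and leaves the allylsilane, the silyl ether and the solvent untouched. The radical cation is electrophilic at C10, the carbon remote from oxygen, and is attacked there by C5, the γ-carbon of the allylsilane; this polarity reversal joins two carbons that are both nucleophilic in the neutral molecule. Ring A closes in a 6-exo mode with respect to both π systems, C9 and C6 staying outside the ring. A second electron is then removed, the β-silyl cation at C6 gives up its silyl group to methanol to leave the C6=C7 vinyl group, and the oxocarbenium ion at C9 takes up methanol to give the dimethyl acetal, while 2,6-lutidine buffers the acid formed. The closest known reaction type is the intramolecular anodic coupling of enol ether radical cations with allylsilanes, which is established for five- and six-membered rings and for the formation of quaternary carbons. C10 and C5 are set together in a chair-like transition state with the C3 silyloxy group and C6 of the E-allylsilane equatorial; at C10 the methyl group takes the axial site facing the axial C4 methyl and C9, which carries the methoxy group, stays equatorial and trans to C6, which gives the (5S,10S) pair from (3S). The step needs C–C bond formation to outrun methanol capture of the radical cation, which the intramolecular six-membered closure and the nucleophilicity of the allylsilane should secure, and it needs facial relay from C3, which rests on the equatorial preference of the bulky silyl ether.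

Step 9
Reactants: 15 tert-butyl{[(1S,3S,4S)-4-(dimethoxymethyl)-3-ethenyl-2,2,4-trimethylcyclohexyl]oxy}dimethylsilane; 16 vinyl bromide (bromoethene)
Product: 18 {[(1S,3S,4S)-3-(but-3-en-1-yl)-4-(dimethoxymethyl)-2,2,4-trimethylcyclohexyl]oxy}(tert-butyl)dimethylsilane, via alkylborane 17 (not isolated)
Conditions: 9-BBN-H, THF, 60 °C; then 16, PdCl2(dppf) (5 mol %), AsPh3, K3PO4 (aq), DMF/THF, rt
Reagents that add atoms: none
Why: Anti-Markovnikov hydroboration of the only alkene puts boron on terminal C7; B-alkyl Suzuki–Miyaura coupling with 16 then adds C8 and C17 as a terminal alkene. The acetal keeps C9 out of reach of the borane, and no stereocentre is touched.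

Step 10
Reactants: 18 {[(1S,3S,4S)-3-(but-3-en-1-yl)-4-(dimethoxymethyl)-2,2,4-trimethylcyclohexyl]oxy}(tert-butyl)dimethylsilane
Product: 19 (1S,2S,4S)-2-(but-3-en-1-yl)-4-[(tert-butyldimethylsilyl)oxy]-1,3,3-trimethylcyclohexane-1-carbaldehyde
Conditions: TsOH·H2O (10 mol %), acetone/H2O, rt
Reagents that add atoms: water O
Why: Acetal hydrolysis in an aqueous medium, so that water and not the pendant alkene captures the oxocarbenium ion. The aldehyde sits on quaternary C10 and cannot enolise or epimerise; the hindered silyl ether survives.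

Step 11
Reactants: 19 (1S,2S,4S)-2-(but-3-en-1-yl)-4-[(tert-butyldimethylsilyl)oxy]-1,3,3-trimethylcyclohexane-1-carbaldehyde; 20 benzyl 4-bromobutyl ether
Product: 22 5-(benzyloxy)-1-{(1S,2S,4S)-2-(but-3-en-1-yl)-4-[(tert-butyldimethylsilyl)oxy]-1,3,3-trimethylcyclohexyl}pentan-1-ol (both C9 epimers), via Grignard reagent 21 (not isolated)
Conditions: 20, Mg, THF, 40 °C; then 19, CeCl3, THF, −78 → 0 °C
Reagents that add atoms: none
Why: Grignard addition to a non-enolisable neopentyl aldehyde, with CeCl3 to suppress β-hydride reduction; it brings C11, C12, C13 and C16 with its oxygen. The carbinol configuration is irrelevant because step 12 removes it.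

Step 12
Reactants: 22 5-(benzyloxy)-1-{(1S,2S,4S)-2-(but-3-en-1-yl)-4-[(tert-butyldimethylsilyl)oxy]-1,3,3-trimethylcyclohexyl}pentan-1-ol
Product: 23 5-(benzyloxy)-1-{(1S,2S,4S)-2-(but-3-en-1-yl)-4-[(tert-butyldimethylsilyl)oxy]-1,3,3-trimethylcyclohexyl}pentan-1-one
Conditions: Dess–Martin periodinane, NaHCO3, CH2Cl2, rt
Reagents that add atoms: none
Why: Mild oxidation of a hindered secondary alcohol; both epimers converge on one ketone, and the alkene, benzyl ether and silyl ether are untouched.

Step 13
Reactants: 23 5-(benzyloxy)-1-{(1S,2S,4S)-2-(but-3-en-1-yl)-4-[(tert-butyldimethylsilyl)oxy]-1,3,3-trimethylcyclohexyl}pentan-1-one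
Product: 25 (1R,2R,4aS,6S,8aS)-1-[4-(benzyloxy)butyl]-6-[(tert-butyldimethylsilyl)oxy]-2,5,5,8a-tetramethyldecahydronaphthalen-1-ol, via titanacycle 24 (not isolated)
Conditions: Cp2Ti(PMe3)2 (1.3 equiv), toluene, rt → 50 °C, PMe3 removed in vacuo; then HCl, Et2O, −78 → 0 °C
Reagents that add atoms: none
Why: Reductive alkene–ketone cyclisation at divalent titanium, a known route from ω-alkenyl ketones to cis-2-methylcycloalkanols: after loss of phosphine, oxidative coupling of the terminal alkene with the ketone forms C8–C9 and gives the oxatitanacyclopentane 24 of tetravalent titanium, closing ring B as a six-membered ring. Protonolysis of Ti–C and Ti–O turns C17 into the methyl group and frees the C9 alcohol. The metallacycle holds oxygen and C17 cis, and the chair with C17 equatorial (away from the axial C20 methyl) and the side chain equatorial sets 8α-methyl and 9α-hydroxyl (8R,9R).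

Step 14
Reactants: 25 (1R,2R,4aS,6S,8aS)-1-[4-(benzyloxy)butyl]-6-[(tert-butyldimethylsilyl)oxy]-2,5,5,8a-tetramethyldecahydronaphthalen-1-ol
Product: 26 (1R,2R,4aS,6S,8aS)-6-[(tert-butyldimethylsilyl)oxy]-1-(4-hydroxybutyl)-2,5,5,8a-tetramethyldecahydronaphthalen-1-ol
Conditions: H2 (1 atm), Pd/C, EtOAc, rt
Reagents that add atoms: none
Why: Hydrogenolysis of the benzyl ether; no alkene remains, and the silyl ether and the tertiary alcohol are inert.

Step 15
Reactants: 26 (1R,2R,4aS,6S,8aS)-6-[(tert-butyldimethylsilyl)oxy]-1-(4-hydroxybutyl)-2,5,5,8a-tetramethyldecahydronaphthalen-1-ol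
Product: 28 (3S,5S,8R,9R,10S)-3-[(tert-butyldimethylsilyl)oxy]-14,15-dinorlabdan-16,9-olide (spiro δ-lactone; C16 carbonyl; ring oxygen on C9), via lactol 27 (not isolated)
Conditions: TEMPO (20 mol %), PhI(OAc)2 (2.5 equiv), CH2Cl2, rt
Reagents that add atoms: none
Why: Oxoammonium oxidation selective for the primary alcohol; the aldehyde is captured by the C9 hydroxyl as the six-membered lactol 27, which is oxidised on to the lactone. C16 thus reaches the acid level and the tertiary alcohol is protected for the enolate step.

Step 16
Reactants: 28 (3S,5S,8R,9R,10S)-3-[(tert-butyldimethylsilyl)oxy]-14,15-dinorlabdan-16,9-olide; 29 (tert-butyldimethylsilyloxy)acetaldehyde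
Product: 30 (3S,5S,8R,9R,10S)-3,15-bis[(tert-butyldimethylsilyl)oxy]-14-hydroxylabdan-16,9-olide (mixture at C13 and C14)
Conditions: LiN(iPr)2, THF, −78 °C; then 29, −78 °C; aq. NH4Cl
Reagents that add atoms: none
Why: Aldol addition of the lactone enolate (C13 is the only enolisable position) forms C13–C14 and brings C14 and C15 with the oxygen that becomes the butenolide ring oxygen. The two new stereocentres are unimportant, since both carbons become sp2 in step 18.

Step 17
Reactants: 30 (3S,5S,8R,9R,10S)-3,15-bis[(tert-butyldimethylsilyl)oxy]-14-hydroxylabdan-16,9-olide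
Product: 33 (3S,5S,8R,9R,10S)-3,9,14-trihydroxylabdan-16,15-olide (mixture at C13 and C14), via primary alcohol 31 (not isolated), via silyl γ-lactone 32 (not isolated)
Conditions: Bu4NF (4 equiv), THF, 0 → 50 °C
Reagents that add atoms: none
Why: Fluoride removes the primary silyl group first (31); the freed C15 oxygen attacks the lactone carbonyl in a 5-exo addition and expels the hindered tertiary C9 alkoxide, so the spiro δ-lactone is exchanged for the more stable γ-lactone 32 and the C9 hydroxyl is released. Warming then cleaves the hindered C3 silyl ether.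

Step 18
Reactants: 33 (3S,5S,8R,9R,10S)-3,9,14-trihydroxylabdan-16,15-olide
Product: 35 (3S,5S,8R,9R,10S)-3-acetoxy-9-hydroxylabd-13-en-16,15-olide (target CNP0117645.1), via diacetate 34 (not isolated)
Conditions: Ac2O, Et3N, DMAP, CH2Cl2, rt; then DBU, rt
Reagents that add atoms: acetic anhydride CC(=O)OC(C)=O
Why: The two secondary hydroxyls (C3, C14) are acetylated while the hindered tertiary C9 hydroxyl is not. The C14 acetate, β to the lactone carbonyl, is then lost by E1cB elimination with DBU, which can only give the C13=C14 butenolide and leaves the 3β-acetate in place.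

## Compound list

1 | ethyl levulinate | CCOC(=O)CCC(C)=O | starting material
2 | ethyl 3-(2-methyl-1,3-dioxolan-2-yl)propanoate | CCOC(=O)CCC1(C)OCCO1 | intermediate
3 | 3-(2-methyl-1,3-dioxolan-2-yl)propanal | O=CCCC1(C)OCCO1 | intermediate
4 | 3-methylbuta-1,2-diene | CC(C)=C=C | starting material
5 | (+)-B-(3-methylbut-2-en-1-yl)diisopinocampheylborane | CC(C)=CCB([C@H]1C[C@H]2C[C@@H]([C@@H]1C)C2(C)C)[C@H]1C[C@H]2C[C@@H]([C@@H]1C)C2(C)C | intermediate (not isolated)
6 | diisopinocampheylborinate of alcohol 7 | CC1(CC[C@H](OB([C@H]2C[C@H]3C[C@@H]([C@@H]2C)C3(C)C)[C@H]2C[C@H]3C[C@@H]([C@@H]2C)C3(C)C)C(C)(C)C=C)OCCO1 | intermediate (not isolated)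
7 | (3S)-4,4-dimethyl-1-(2-methyl-1,3-dioxolan-2-yl)hex-5-en-3-ol | CC1(CC[C@H](O)C(C)(C)C=C)OCCO1 | intermediate
8 | tert-butyl{[(3S)-4,4-dimethyl-1-(2-methyl-1,3-dioxolan-2-yl)hex-5-en-3-yl]oxy}dimethylsilane | CC1(CC[C@H](O[Si](C)(C)C(C)(C)C)C(C)(C)C=C)OCCO1 | intermediate
9 | (5S)-5-[(tert-butyldimethylsilyl)oxy]-6,6-dimethyloct-7-en-2-one | CC(=O)CC[C@H](O[Si](C)(C)C(C)(C)C)C(C)(C)C=C | intermediate
10 | allyltrimethylsilane | C=CC[Si](C)(C)C | starting material
11 | (5S,7E)-5-[(tert-butyldimethylsilyl)oxy]-6,6-dimethyl-9-(trimethylsilyl)non-7-en-2-one | CC(=O)CC[C@H](O[Si](C)(C)C(C)(C)C)C(C)(C)/C=C/C[Si](C)(C)C | intermediate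
12 | (methoxymethyl)triphenylphosphonium chloride | [Cl-].COC[P+](c1ccccc1)(c1ccccc1)c1ccccc1 | starting material
13 | (methoxymethylidene)triphenylphosphorane | COC=P(c1ccccc1)(c1ccccc1)c1ccccc1 | intermediate (not isolated)
14 | tert-butyl{[(1E,5S,7E)-1-methoxy-2,6,6-trimethyl-9-(trimethylsilyl)nona-1,7-dien-5-yl]oxy}dimethylsilane | CO/C=C(\C)CC[C@H](O[Si](C)(C)C(C)(C)C)C(C)(C)/C=C/C[Si](C)(C)C | intermediate
15 | tert-butyl{[(1S,3S,4S)-4-(dimethoxymethyl)-3-ethenyl-2,2,4-trimethylcyclohexyl]oxy}dimethylsilane | C[Si](C)(C(C)(C)C)O[C@H]1CC[C@@](C(OC)OC)(C)[C@@H](C=C)C1(C)C | intermediate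
16 | vinyl bromide | C=CBr | starting material
17 | B-alkyl-9-borabicyclo[3.3.1]nonane from 15 (boron on C7) | C[Si](C)(C(C)(C)C)O[C@H]1CC[C@@](C(OC)OC)(C)[C@@H](CCB2C3CCCC2CCC3)C1(C)C | intermediate (not isolated)
18 | {[(1S,3S,4S)-3-(but-3-en-1-yl)-4-(dimethoxymethyl)-2,2,4-trimethylcyclohexyl]oxy}(tert-butyl)dimethylsilane | C[Si](C)(C(C)(C)C)O[C@H]1CC[C@@](C(OC)OC)(C)[C@@H](CCC=C)C1(C)C | intermediate
19 | (1S,2S,4S)-2-(but-3-en-1-yl)-4-[(tert-butyldimethylsilyl)oxy]-1,3,3-trimethylcyclohexane-1-carbaldehyde | C[Si](C)(C(C)(C)C)O[C@H]1CC[C@@](C=O)(C)[C@@H](CCC=C)C1(C)C | intermediate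
20 | benzyl 4-bromobutyl ether | BrCCCCOCc1ccccc1 | starting material
21 | [4-(benzyloxy)butyl]magnesium bromide | Br[Mg]CCCCOCc1ccccc1 | intermediate (not isolated)
22 | 5-(benzyloxy)-1-{(1S,2S,4S)-2-(but-3-en-1-yl)-4-[(tert-butyldimethylsilyl)oxy]-1,3,3-trimethylcyclohexyl}pentan-1-ol (both C9 epimers) | C[Si](C)(C(C)(C)C)O[C@H]1CC[C@@](C(O)CCCCOCc2ccccc2)(C)[C@@H](CCC=C)C1(C)C | intermediate
23 | 5-(benzyloxy)-1-{(1S,2S,4S)-2-(but-3-en-1-yl)-4-[(tert-butyldimethylsilyl)oxy]-1,3,3-trimethylcyclohexyl}pentan-1-one | C[Si](C)(C(C)(C)C)O[C@H]1CC[C@@](C(=O)CCCCOCc2ccccc2)(C)[C@@H](CCC=C)C1(C)C | intermediate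
24 | bis(cyclopentadienyl) oxatitanacyclopentane fused at C8–C9 (Ti bonded to the C9 oxygen and to C17) | C[Si](C)(C(C)(C)C)O[C@H]1CC[C@@]2(C)[C@@H](CC[C@@H](C[Ti]3(C4C=CC=C4)C4C=CC=C4)[C@]2(O3)CCCCOCc2ccccc2)C1(C)C | intermediate (not isolated)
25 | (1R,2R,4aS,6S,8aS)-1-[4-(benzyloxy)butyl]-6-[(tert-butyldimethylsilyl)oxy]-2,5,5,8a-tetramethyldecahydronaphthalen-1-ol | C[Si](C)(C(C)(C)C)O[C@H]1CC[C@@]2(C)[C@@H](CC[C@@H](C)[C@]2(O)CCCCOCc2ccccc2)C1(C)C | intermediate
26 | (1R,2R,4aS,6S,8aS)-6-[(tert-butyldimethylsilyl)oxy]-1-(4-hydroxybutyl)-2,5,5,8a-tetramethyldecahydronaphthalen-1-ol | C[Si](C)(C(C)(C)C)O[C@H]1CC[C@@]2(C)[C@@H](CC[C@@H](C)[C@]2(O)CCCCO)C1(C)C | intermediate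
27 | (3S,5S,8R,9R,10S)-3-[(tert-butyldimethylsilyl)oxy]-9,16-epoxy-14,15-dinorlabdan-16-ol (lactol, both anomers) | C[Si](C)(C(C)(C)C)O[C@H]1CC[C@@]2(C)[C@@H](CC[C@@H](C)[C@]23CCCC(O)O3)C1(C)C | intermediate (not isolated)
28 | (3S,5S,8R,9R,10S)-3-[(tert-butyldimethylsilyl)oxy]-14,15-dinorlabdan-16,9-olide (spiro δ-lactone) | C[Si](C)(C(C)(C)C)O[C@H]1CC[C@@]2(C)[C@@H](CC[C@@H](C)[C@]23CCCC(=O)O3)C1(C)C | intermediate
29 | (tert-butyldimethylsilyloxy)acetaldehyde | O=CCO[Si](C)(C)C(C)(C)C | starting material
30 | (3S,5S,8R,9R,10S)-3,15-bis[(tert-butyldimethylsilyl)oxy]-14-hydroxylabdan-16,9-olide (mixture at C13 and C14) | C[Si](C)(C(C)(C)C)O[C@H]1CC[C@@]2(C)[C@@H](CC[C@@H](C)[C@]23CCC(C(O)CO[Si](C)(C)C(C)(C)C)C(=O)O3)C1(C)C | intermediate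
31 | (3S,5S,8R,9R,10S)-3-[(tert-butyldimethylsilyl)oxy]-14,15-dihydroxylabdan-16,9-olide | C[Si](C)(C(C)(C)C)O[C@H]1CC[C@@]2(C)[C@@H](CC[C@@H](C)[C@]23CCC(C(O)CO)C(=O)O3)C1(C)C | intermediate (not isolated)
32 | (3S,5S,8R,9R,10S)-3-[(tert-butyldimethylsilyl)oxy]-9,14-dihydroxylabdan-16,15-olide | C[Si](C)(C(C)(C)C)O[C@H]1CC[C@@]2(C)[C@@H](CC[C@@H](C)[C@]2(O)CCC2C(O)COC2=O)C1(C)C | intermediate (not isolated)
33 | (3S,5S,8R,9R,10S)-3,9,14-trihydroxylabdan-16,15-olide (mixture at C13 and C14) | O[C@H]1CC[C@@]2(C)[C@@H](CC[C@@H](C)[C@]2(O)CCC2C(O)COC2=O)C1(C)C | intermediate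
34 | (3S,5S,8R,9R,10S)-3,14-diacetoxy-9-hydroxylabdan-16,15-olide | CC(=O)O[C@H]1CC[C@@]2(C)[C@@H](CC[C@@H](C)[C@]2(O)CCC2C(OC(C)=O)COC2=O)C1(C)C | intermediate (not isolated)
35 | (3S,5S,8R,9R,10S)-3-acetoxy-9-hydroxylabd-13-en-16,15-olide (CNP0117645.1) | CC(=O)O[C@H]1CC[C@@]2(C)[C@@H](CC[C@@H](C)[C@]2(O)CCC2=CCOC2=O)C1(C)C | target

## Step count and least certain steps

Total step count: 18. Longest linear sequence: 18 steps (1 → 35); all other inputs are commercial.

**Step 8 (key step).** Two processes are most likely to fail.
- Poor facial relay: the preference for an equatorial C3 silyloxy group in the chair is modest because it is gauche to both C4 methyls, and the preference for C9 over the methyl group in the equatorial site at C10 is also not large. Either would lower the selectivity for the (5S,10S) pair.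
- Solvent capture before cyclisation: the new bond joins C5, next to quaternary C4, to the carbon that becomes quaternary C10, so bond formation may be slow enough for methanol to trap the radical cation.

Fallback, from ketone 9 back to acetal 15, by two-electron allylic alkylation instead of radical-cation chemistry: Wittig reaction of 9 with ylide 13 should give the enol ether tert-butyl{[(1E,5S)-1-methoxy-2,6,6-trimethylocta-1,7-dien-5-yl]oxy}dimethylsilane F1. Oxalic acid in wet THF should give the α-methyl aldehyde (5S)-5-[(tert-butyldimethylsilyl)oxy]-2,6,6-trimethyloct-7-enal F2. Cross-metathesis of its vinyl group with allyl methyl carbonate (second-generation Hoveyda–Grubbs catalyst) should give the allylic carbonate (2E,5S)-5-[(tert-butyldimethylsilyl)oxy]-4,4,8-trimethyl-9-oxonon-2-en-1-yl methyl carbonate F3. Pd(PPh3)4 with pyrrolidine should then close ring A by intramolecular Tsuji–Trost allylation of the enamine, C10 attacking the C5 end of the π-allyl complex of divalent palladium, to give (1S,2S,4S)-4-[(tert-butyldimethylsilyl)oxy]-2-ethenyl-1,3,3-trimethylcyclohexane-1-carbaldehyde F4. HC(OMe)3, MeOH and PPTS return 15.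

**Step 6.** The vinyl group sits on a quaternary carbon next to the silyloxy-bearing carbon, so productive metathesis may be slow and self-metathesis of 10 may consume the catalyst before conversion is complete.

Fallback, from silyl ether 8 back to acetal 15, by olefination instead of metathesis: ozonolysis of 8 (O3, CH2Cl2, −78 °C; PPh3) should give the aldehyde (3S)-3-[(tert-butyldimethylsilyl)oxy]-2,2-dimethyl-5-(2-methyl-1,3-dioxolan-2-yl)pentanal F5. Wittig reaction with Ph3P=CHCH2SiMe3 should give mainly the Z allylsilane tert-butyl{[(3S,5Z)-4,4-dimethyl-1-(2-methyl-1,3-dioxolan-2-yl)-7-(trimethylsilyl)hept-5-en-3-yl]oxy}dimethylsilane F6. PPTS in wet acetone should free the ketone (5S,7Z)-5-[(tert-butyldimethylsilyl)oxy]-6,6-dimethyl-9-(trimethylsilyl)non-7-en-2-one F7. The conditions of step 7 should give the enol ether tert-butyl{[(1E,5S,7Z)-1-methoxy-2,6,6-trimethyl-9-(trimethylsilyl)nona-1,7-dien-5-yl]oxy}dimethylsilane F8, and the electrolysis of step 8 leads to 15, in which the C5=C6 geometry no longer exists. The facial selectivity with the Z allylsilane may differ.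

**Step 13.** The ketone is flanked by quaternary C10 and may fail to enter the metallacycle, so that simple carbonyl reduction or alkene isomerisation takes over. Six-membered closure is also less favoured than five-membered closure, and closure through a trans-fused metallacycle would give the C9 epimer.

Fallback, from ketone 23 back to alcohol 25 without a new compound, by a radical instead of an organometallic closure: Fe(acac)3 and PhSiH3 in EtOH at 60 °C should transfer a hydrogen atom to C17, and the secondary C8 radical should add to the C9 carbonyl in a chair with the methyl group and the side chain equatorial, followed by reduction of the alkoxy radical.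

**Step 17.** Retro-aldol cleavage of the β-hydroxy lactone under basic fluoride, or an incomplete ring switch from the δ- to the γ-lactone, would leave material that cannot give the butenolide in step 18.

Fallback, from lactone 28 to target 35, closing the butenolide by metathesis instead of lactone exchange: α-methylenation of 28 (LiN(iPr)2; Eschenmoser's salt; MeI; NaHCO3) should give the α-methylene spiro δ-lactone F9. Hydrolysis with LiOH and O-alkylation of the carboxylate with allyl bromide should give the allyl 2-methylene ester with free C9 hydroxyl F10. Ring-closing metathesis with second-generation Grubbs catalyst should give the 3-silyloxy butenolide F11. Aqueous HF in MeCN should give the 3-hydroxy butenolide F12, and Ac2O in pyridine gives 35.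

## Further compounds

F1 | step 8 | tert-butyl{[(1E,5S)-1-methoxy-2,6,6-trimethylocta-1,7-dien-5-yl]oxy}dimethylsilane | CO/C=C(\C)CC[C@H](O[Si](C)(C)C(C)(C)C)C(C)(C)C=C
F2 | step 8 | (5S)-5-[(tert-butyldimethylsilyl)oxy]-2,6,6-trimethyloct-7-enal (both C2 epimers) | O=CC(C)CC[C@H](O[Si](C)(C)C(C)(C)C)C(C)(C)C=C
F3 | step 8 | (2E,5S)-5-[(tert-butyldimethylsilyl)oxy]-4,4,8-trimethyl-9-oxonon-2-en-1-yl methyl carbonate | O=CC(C)CC[C@H](O[Si](C)(C)C(C)(C)C)C(C)(C)/C=C/COC(=O)OC
F4 | step 8 | (1S,2S,4S)-4-[(tert-butyldimethylsilyl)oxy]-2-ethenyl-1,3,3-trimethylcyclohexane-1-carbaldehyde | C[Si](C)(C(C)(C)C)O[C@H]1CC[C@@](C=O)(C)[C@@H](C=C)C1(C)C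
F5 | step 6 | (3S)-3-[(tert-butyldimethylsilyl)oxy]-2,2-dimethyl-5-(2-methyl-1,3-dioxolan-2-yl)pentanal | CC1(CC[C@H](O[Si](C)(C)C(C)(C)C)C(C)(C)C=O)OCCO1
F6 | step 6 | tert-butyl{[(3S,5Z)-4,4-dimethyl-1-(2-methyl-1,3-dioxolan-2-yl)-7-(trimethylsilyl)hept-5-en-3-yl]oxy}dimethylsilane | CC1(CC[C@H](O[Si](C)(C)C(C)(C)C)C(C)(C)/C=C\C[Si](C)(C)C)OCCO1
F7 | step 6 | (5S,7Z)-5-[(tert-butyldimethylsilyl)oxy]-6,6-dimethyl-9-(trimethylsilyl)non-7-en-2-one | CC(=O)CC[C@H](O[Si](C)(C)C(C)(C)C)C(C)(C)/C=C\C[Si](C)(C)C
F8 | step 6 | tert-butyl{[(1E,5S,7Z)-1-methoxy-2,6,6-trimethyl-9-(trimethylsilyl)nona-1,7-dien-5-yl]oxy}dimethylsilane | CO/C=C(\C)CC[C@H](O[Si](C)(C)C(C)(C)C)C(C)(C)/C=C\C[Si](C)(C)C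
F0 | step 13 | none | none
F9 | step 17 | α-methylene spiro δ-lactone from 28 (exocyclic methylene on C13) | C[Si](C)(C(C)(C)C)O[C@H]1CC[C@@]2(C)[C@@H](CC[C@@H](C)[C@]23CCC(=C)C(=O)O3)C1(C)C
F10 | step 17 | allyl 2-methylene ester with free C9 hydroxyl and 3-silyl ether | C[Si](C)(C(C)(C)C)O[C@H]1CC[C@@]2(C)[C@@H](CC[C@@H](C)[C@]2(O)CCC(=C)C(=O)OCC=C)C1(C)C
F11 | step 17 | (3S,5S,8R,9R,10S)-3-[(tert-butyldimethylsilyl)oxy]-9-hydroxylabd-13-en-16,15-olide | C[Si](C)(C(C)(C)C)O[C@H]1CC[C@@]2(C)[C@@H](CC[C@@H](C)[C@]2(O)CCC2=CCOC2=O)C1(C)C
F12 | step 17 | (3S,5S,8R,9R,10S)-3,9-dihydroxylabd-13-en-16,15-olide | O[C@H]1CC[C@@]2(C)[C@@H](CC[C@@H](C)[C@]2(O)CCC2=CCOC2=O)C1(C)C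
A1 | alternative 1 | 3β-hydroxy trans-decalin with C8 ketone and C9 methyl ester (labdane numbering) | O[C@H]1CC[C@@]2(C)[C@@H](CCC(=O)[C@@H]2C(=O)OC)C1(C)C
A2 | alternative 1 | methyl (6E)-9-[(2S)-3,3-dimethyloxiran-2-yl]-7-methyl-3-oxonon-6-enoate | COC(=O)CC(=O)CC/C=C(\C)CC[C@@H]1OC1(C)C
A3 | alternative 2 | trans-fused octalin with 3-silyl ether, C6=C7 alkene, C8 triethylsilyl ether and C9 methyl ester | C[Si](C)(C(C)(C)C)O[C@H]1CC[C@@]2(C)[C@@H](C=C[C@H](O[Si](CC)(CC)CC)[C@@H]2C(=O)OC)C1(C)C
A4 | alternative 2 | methyl (2E,6S,8E,10E)-6-[(tert-butyldimethylsilyl)oxy]-3,7,7-trimethyl-11-[(triethylsilyl)oxy]undeca-2,8,10-trienoate | COC(=O)/C=C(\C)CC[C@H](O[Si](C)(C)C(C)(C)C)C(C)(C)/C=C/C=C/O[Si](CC)(CC)CC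
A5 | alternative 3 | decalin with C9 tertiary alcohol, C8 formyl group and 4-(benzyloxy)butyl chain | C[Si](C)(C(C)(C)C)O[C@H]1CC[C@@]2(C)[C@@H](CC[C@@H](C=O)[C@]2(O)CCCCOCc2ccccc2)C1(C)C
A6 | alternative 3 | ring A ketone with iodomethyl group on C5 | C[Si](C)(C(C)(C)C)O[C@H]1CC[C@@](C(=O)CCCCOCc2ccccc2)(C)[C@@H](CI)C1(C)C
A7 | alternative 3 | acrolein | C=CC=O
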